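I looked first for what stood still.

| setting | red | amber | flask |
|---|---|---|---|
| substrate | 1.5 M | 2.2 M | 1.5 M |
| remark | the very flask that is asked about, followed so far | run made earlier |  |
| time |  |  | 2.5 h |

| run | time / min | substrate / % | target / % |
|---|---|---|---|
| red | 15.0 | 41.1 | 46.8 |
| red | 30.0 | 32.2 | 50.9 |
| red | 50.0 | 30.0 | 50.6 |
| red | 60.0 | 29.5 | 50.6 |
| amber | 12.0 | 42.8 | 49.4 |
| amber | 40.0 | 20.9 | 66.1 |
| amber | 60.0 | 20.0 | 66.4 |
| amber | 120 | 20.3 | 66.6 |

(standard deviation of a reading: 0.3 percentage points)

* the state of affairs at 2.5 h: stopped, and by what, or still going (forward and back rates have come level / all of the substrate has reacted / it is still moving)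
* part of the substrate gone at 2.5 h
* the target standing at 2.5 h, as a percentage of the substrate charged
* the isomer of the product standing at 2.5 h, as a percentage of the substrate charged

- a reading or a percentage of target counts all its forms, free or not
- the reaction counts as stopped when no species that holds the substrate changes by six tenths of a point or more over the second half of the time

The flask asked about is the red run followed on to 2.5 h, but red ends at 60.0 min, so I needed amber to show that such a flask stays put. Over the second half of its time, from 60.0 min to 120 min, amber's substrate went from 20.0 % to 20.3 % and its target from 66.4 % to 66.6 %, so it had stopped with substrate left, which I took for thermodynamic control.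

But the two runs stopped at different shares of their charges. So I multiplied each share by its charge: amber's last reading gave 0.447 M and red's 0.443 M. I called this product the standing substrate and froze it.

On the flask's charge, it left 29.8 % of the substrate, so 70.2 % was gone. By the balance, amber held 0.288 M of isomer of the product. Frozen the same way, that gave the flask 19.2 % of isomer and 51.0 % of target.

The forecast, whose figures differ a little from mine, said that forward and back rates have come level, with 70.4 % gone, target 50.7 % and isomer of the product 19.7 %. As what capped the dissolved target, it named as probable “a separate solid or bound form that absorbs the excess”.

In the flask, forward and back rates have come level, with 70.8 % gone, target 50.3 % and isomer of the product 20.5 %.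

    target ⇌ isomer of the product (K = 0.440, k = 0.0350 min⁻¹)
    crystals ⇌ target, rate k2*(cs2 - [target]) while solid is left; crystals form when [target] > cs2 (solubility = 0.700 M, k = 8.00 min⁻¹)
    substrate ⇌ target (K = 1.60, k = 0.100 min⁻¹)

Crystals stood at 3.63 % in the flask at 2.50 h, counted in its target. The flask kept 29 % of its substrate, where the standing substrate had given 29.8 %. For a neighbour flask charged with 2.5 M, the standing substrate gives 17.9 %, and that neighbour held 17.5 %.

The runs were generated by integration with made-up constants; the scatter is artificial.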